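## Retrosynthetic overview

1. Target 17 ⇐ 16: acetolysis of an exo-norbornenyl tosylate (homoallyl → cyclopropylcarbinyl cation) closes the cyclopropane (C9–C10) and delivers the C11 acetate. 16 ⇐ 14 by lactone/pivalate reduction and selective acetylation.
2. 14 ⇐ 13: intramolecular Diels–Alder reaction of a 1,3-disubstituted cyclopentadiene with a (Z)-α-(tosyloxymethylidene)butyrolactone forms C1–C6 and C8–C9, i.e. the cyclohexane and the bicyclo[2.2.1]heptene in one step.
3. 13 ⇐ 9: diene from a 3-substituted cyclopentenone (MeLi/CeCl3, then dehydration); dienophile by formylation/tosylation of the lactone. 9 ⇐ 6 by allylation, Wacker oxidation and aldol condensation.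
4. 6 ⇐ 3 + 2: Felkin-selective Mukaiyama aldol of lactone aldehyde 4 (from the L-glutamic-acid-derived lactone 3) with the enol silane of 3-methylbutan-2-one.
5. Ring order: lactone (bought) → cyclopentenone/cyclopentadiene → cyclohexane + norbornene (cycloaddition) → cyclopropane (solvolysis).

Labels used for discussion: C1 quaternary carbon bearing C12H2OAc; C2 CH2; C3 CHOH; C4 CHOAc; C5 CMe2; C6 cage apex; C7 CH2; C8, C9, C10 cyclopropane (C10 bears CH3); C11 CHOAc.

Assumption: compounds 1 and 3 are bought (3 is the lactone made on scale from L-glutamic acid); all reagents are catalogue items.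

## Route

Step 1
Reactants: 1 3-bromo-3-methylbutan-2-one
Product: 2 3-methyl-2-(trimethylsilyloxy)but-2-ene
Conditions: Zn dust, Me3SiCl, Et2O–MeCN, 0 °C → rt
Reagents that add atoms: chlorotrimethylsilane, C[Si](C)(C)Cl
Why: Reformatsky-type zinc insertion into the tertiary C–Br bond and O-silylation of the zinc enolate give the tetrasubstituted silyl enol ether regiospecifically; no stereocentre is involved.

Step 2
Reactants: 3 (5S)-5-(hydroxymethyl)oxolan-2-one
Product: 4 (2S)-5-oxooxolane-2-carbaldehyde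
Conditions: Dess–Martin periodinane, CH2Cl2, 0 °C → rt (used crude)
Reagents that add atoms: none
Why: Dess–Martin oxidation of the primary alcohol is neutral and does not epimerise the bought C3 centre.

Step 3
Reactants: 4 (2S)-5-oxooxolane-2-carbaldehyde; 2 3-methyl-2-(trimethylsilyloxy)but-2-ene
Product: 5 (5S)-5-[(1R)-1-hydroxy-2,2-dimethyl-3-oxobutyl]oxolan-2-one
Conditions: BF3·OEt2, CH2Cl2, −78 °C
Reagents that add atoms: none
Why: Mukaiyama aldol through an open transition state; with the non-chelating Lewis acid the α-acyloxy centre C3 directs attack by polar Felkin–Anh (Cornforth) control, setting C4 as R (anti to the lactone oxygen) while the quaternary C5 is formed.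

Step 4
Reactants: 5 (5S)-5-[(1R)-1-hydroxy-2,2-dimethyl-3-oxobutyl]oxolan-2-one
Product: 6 (1R)-2,2-dimethyl-3-oxo-1-[(2S)-5-oxooxolan-2-yl]butyl 2,2-dimethylpropanoate
Conditions: PivCl, pyridine, DMAP (cat.), CH2Cl2, 0 → 40 °C
Reagents that add atoms: pivaloyl chloride, CC(C)(C)C(Cl)=O
Why: DMAP-catalysed acylation; the pivalate has no α-hydrogen, blocks retro-aldol cleavage in the later base steps and is removed without an extra step in step 12.

Step 5
Reactants: 6 (1R)-2,2-dimethyl-3-oxo-1-[(2S)-5-oxooxolan-2-yl]butyl 2,2-dimethylpropanoate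
Product: 7 (1R)-2,2-dimethyl-3-oxo-1-[(2S)-5-oxooxolan-2-yl]hept-6-en-1-yl 2,2-dimethylpropanoate
Conditions: LiN(i-Pr)2 (1.05 equiv), THF, −78 °C; allyl bromide, DMPU, −78 → −20 °C
Reagents that add atoms: allyl bromide, C=CCBr
Why: Kinetic enolate alkylation; the methyl group is the only enolisable position of the ketone (C5 is quaternary) and is far more acidic than the lactone α-CH2.

Step 6
Reactants: 7 (1R)-2,2-dimethyl-3-oxo-1-[(2S)-5-oxooxolan-2-yl]hept-6-en-1-yl 2,2-dimethylpropanoate
Product: 8 (1R)-2,2-dimethyl-3,6-dioxo-1-[(2S)-5-oxooxolan-2-yl]heptyl 2,2-dimethylpropanoate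
Conditions: PdCl2 (10 mol %), CuCl, O2 (1 atm), DMF–H2O 7:1, rt
Reagents that add atoms: water, O
Why: Tsuji–Wacker oxidation; Markovnikov hydroxypalladation of the terminal alkene gives the methyl ketone and hence the 1,4-diketone.

Step 7
Reactants: 8 (1R)-2,2-dimethyl-3,6-dioxo-1-[(2S)-5-oxooxolan-2-yl]heptyl 2,2-dimethylpropanoate
Product: 9 (1R)-2-methyl-2-(3-oxocyclopent-1-en-1-yl)-1-[(2S)-5-oxooxolan-2-yl]propyl 2,2-dimethylpropanoate
Conditions: KOt-Bu (20 mol %), t-BuOH–THF, rt
Reagents that add atoms: none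
Why: Intramolecular aldol condensation; only the terminal methyl can close a five-membered ring onto the C6 ketone, so a single 3-substituted cyclopentenone forms irreversibly.

Step 8
Reactants: 9 (1R)-2-methyl-2-(3-oxocyclopent-1-en-1-yl)-1-[(2S)-5-oxooxolan-2-yl]propyl 2,2-dimethylpropanoate
Product: 10 (1R)-2-(3-hydroxy-3-methylcyclopent-1-en-1-yl)-2-methyl-1-[(2S)-5-oxooxolan-2-yl]propyl 2,2-dimethylpropanoate (both carbinol epimers)
Conditions: MeLi, CeCl3, THF, −78 °C
Reagents that add atoms: methyllithium, [Li]C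
Why: Organocerium 1,2-addition is chemoselective for the enone carbonyl over lactone and pivalate and does not enolise; the new carbinol centre is unselective and is destroyed in step 11.

Step 9
Reactants: 10 (1R)-2-(3-hydroxy-3-methylcyclopent-1-en-1-yl)-2-methyl-1-[(2S)-5-oxooxolan-2-yl]propyl 2,2-dimethylpropanoate
Product: 11 (1R)-2-(3-hydroxy-3-methylcyclopent-1-en-1-yl)-1-[(2S)-4-(hydroxymethylidene)-5-oxooxolan-2-yl]-2-methylpropyl 2,2-dimethylpropanoate
Conditions: NaH (2.2 equiv), HCO2Et, THF, 0 °C → rt; AcOH quench at 0 °C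
Reagents that add atoms: ethyl formate, CCOC=O
Why: Claisen formylation at the lactone α-carbon (C1), the only acidic C–H left in 10, supplies C9 as a stable hydroxymethylidene lactone.

Step 10
Reactants: 11 (1R)-2-(3-hydroxy-3-methylcyclopent-1-en-1-yl)-1-[(2S)-4-(hydroxymethylidene)-5-oxooxolan-2-yl]-2-methylpropyl 2,2-dimethylpropanoate
Product: 12 (1R)-2-(3-hydroxy-3-methylcyclopent-1-en-1-yl)-2-methyl-1-[(2S,4Z)-4-{[(4-methylbenzenesulfonyl)oxy]methylidene}-5-oxooxolan-2-yl]propyl 2,2-dimethylpropanoate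
Conditions: TsCl, TMEDA, LiCl, MeCN, 0 °C
Reagents that add atoms: p-toluenesulfonyl chloride, Cc1ccc(cc1)S(Cl)(=O)=O
Why: O-sulfonylation of the lithium-chelated enolate gives the (Z)-enol tosylate (OTs cis to the lactone carbonyl), and the amine base leaves the tertiary alcohol untouched.

Step 11
Reactants: 12 (Z)-enol tosylate carbinol
Product: 14 norbornene lactone tosylate (cycloadduct), via cyclopentadiene enol tosylate 13 (not isolated)
Conditions: Burgess reagent, toluene, 50 °C; then dilute to 0.005 M, BHT (cat.), 110 °C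
Reagents that add atoms: none
Why: Burgess dehydration gives cyclopentadiene 13, which undergoes an intramolecular Diels–Alder reaction on the lactone face that carries C4, so C3 fixes C1; the exo-carbonyl/endo-alkyl preference of α-alkylidene butyrolactones places C12 syn to C7 and C2 endo, which sets C6, C8 and C9 (OTs exo); the 1,5-H-shift isomers of 13 equilibrate and only 13 bonds through an unsubstituted diene terminus.

Step 12
Reactants: 14 norbornene lactone tosylate (cycloadduct)
Product: 15 norbornene triol tosylate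
Conditions: i-Bu2AlH (6 equiv), CH2Cl2, −78 → 0 °C
Reagents that add atoms: none
Why: Hydride reduction opens the lactone to the C12 primary alcohol and the C3 alcohol and cleaves the pivalate; the neopentyl exo tosylate is inert and cis to the new alkoxide, so it is not displaced.

Step 13
Reactants: 15 norbornene triol tosylate
Product: 16 12,4-di-O-acetyl norbornene tosylate (3-OH free)
Conditions: Ac2O, pyridine, 0 °C → rt, 24 h
Reagents that add atoms: acetic anhydride, CC(=O)OC(C)=O
Why: Selective acylation; the primary C12 hydroxyl and the equatorial C4 hydroxyl react, whereas the axial C3 hydroxyl, 1,3-diaxial to C12 and to a C5 methyl, is too hindered under DMAP-free conditions.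

Step 14
Reactants: 16 12,4-di-O-acetyl norbornene tosylate (3-OH free)
Product: 17 target CNP0111873.1
Conditions: NaOAc, AcOH, 70 °C
Reagents that add atoms: sodium acetate, CC(=O)[O-].[Na+]; acetic acid (solvent), CC(=O)O
Why: Buffered acetolysis with homoallylic π-participation (norbornenyl → nortricyclyl cation): C10 attacks C9 anti to the exo tosylate, closing the cyclopropane and fixing C9 and C10, and acetate captures C11 from the face syn to C7, anti to the participating bond and away from C2, which sets C11.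

## Compound list

1 | 3-bromo-3-methylbutan-2-one | CC(=O)C(C)(C)Br | starting material
2 | 3-methyl-2-(trimethylsilyloxy)but-2-ene | CC(C)=C(C)O[Si](C)(C)C | intermediate
3 | (5S)-5-(hydroxymethyl)oxolan-2-one | O=C1CC[C@H](O1)CO | starting material
4 | (2S)-5-oxooxolane-2-carbaldehyde | O=C1CC[C@H](O1)C=O | intermediate
5 | (5S)-5-[(1R)-1-hydroxy-2,2-dimethyl-3-oxobutyl]oxolan-2-one | O=C1CC[C@H](O1)[C@H](O)C(C)(C)C(C)=O | intermediate
6 | (1R)-2,2-dimethyl-3-oxo-1-[(2S)-5-oxooxolan-2-yl]butyl 2,2-dimethylpropanoate | O=C1CC[C@H](O1)[C@H](OC(=O)C(C)(C)C)C(C)(C)C(C)=O | intermediate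
7 | (1R)-2,2-dimethyl-3-oxo-1-[(2S)-5-oxooxolan-2-yl]hept-6-en-1-yl 2,2-dimethylpropanoate | O=C1CC[C@H](O1)[C@H](OC(=O)C(C)(C)C)C(C)(C)C(=O)CCC=C | intermediate
8 | (1R)-2,2-dimethyl-3,6-dioxo-1-[(2S)-5-oxooxolan-2-yl]heptyl 2,2-dimethylpropanoate | O=C1CC[C@H](O1)[C@H](OC(=O)C(C)(C)C)C(C)(C)C(=O)CCC(C)=O | intermediate
9 | (1R)-2-methyl-2-(3-oxocyclopent-1-en-1-yl)-1-[(2S)-5-oxooxolan-2-yl]propyl 2,2-dimethylpropanoate | O=C1CC[C@H](O1)[C@H](OC(=O)C(C)(C)C)C(C)(C)C2=CC(=O)CC2 | intermediate
10 | (1R)-2-(3-hydroxy-3-methylcyclopent-1-en-1-yl)-2-methyl-1-[(2S)-5-oxooxolan-2-yl]propyl 2,2-dimethylpropanoate (both carbinol epimers) | O=C1CC[C@H](O1)[C@H](OC(=O)C(C)(C)C)C(C)(C)C2=CC(C)(O)CC2 | intermediate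
11 | (1R)-2-(3-hydroxy-3-methylcyclopent-1-en-1-yl)-1-[(2S)-4-(hydroxymethylidene)-5-oxooxolan-2-yl]-2-methylpropyl 2,2-dimethylpropanoate (enol geometry not fixed) | OC=C1C[C@H](OC1=O)[C@H](OC(=O)C(C)(C)C)C(C)(C)C2=CC(C)(O)CC2 | intermediate
12 | (1R)-2-(3-hydroxy-3-methylcyclopent-1-en-1-yl)-2-methyl-1-[(2S,4Z)-4-{[(4-methylbenzenesulfonyl)oxy]methylidene}-5-oxooxolan-2-yl]propyl 2,2-dimethylpropanoate | Cc1ccc(cc1)S(=O)(=O)O/C=C2/C[C@H](OC2=O)[C@H](OC(=O)C(C)(C)C)C(C)(C)C3=CC(C)(O)CC3 | intermediate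
13 | (1R)-2-methyl-2-(3-methylcyclopenta-1,3-dien-1-yl)-1-[(2S,4Z)-4-{[(4-methylbenzenesulfonyl)oxy]methylidene}-5-oxooxolan-2-yl]propyl 2,2-dimethylpropanoate | Cc1ccc(cc1)S(=O)(=O)O/C=C2/C[C@H](OC2=O)[C@H](OC(=O)C(C)(C)C)C(C)(C)C3=CC(C)=CC3 | intermediate (not isolated)
14 | cycloadduct: 10-methylnorborn-10-ene (bridgeheads C6 and C8, C7 methano bridge) fused at C1–C6 to the new cyclohexane; C12(=O)–O3 γ-lactone bridge retained with C12 exo on C1 (syn to C7) and C2 endo; 4-pivaloyloxy cis to O3; 9-exo-tosyloxy | O=C1[C@]23C[C@H](O1)[C@H](OC(=O)C(C)(C)C)C(C)(C)[C@]24C[C@H]([C@@H]3OS(=O)(=O)c5ccc(C)cc5)C(C)=C4 | intermediate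
15 | norbornene triol tosylate: as 14 with C12H2OH, 3-OH and 4-OH free (all on the C7 face of the cyclohexane), 9-exo-OTs | OC[C@]12C[C@H](O)[C@H](O)C(C)(C)[C@]13C[C@H]([C@@H]2OS(=O)(=O)c4ccc(C)cc4)C(C)=C3 | intermediate
16 | 12-O,4-O-diacetate of 15 (3-OH free, 9-exo-OTs) | CC(=O)OC[C@]12C[C@H](O)[C@H](OC(C)=O)C(C)(C)[C@]13C[C@H]([C@@H]2OS(=O)(=O)c4ccc(C)cc4)C(C)=C3 | intermediate
17 | CNP0111873.1: 4,11,12-tri-O-acetyl-3-hydroxy nortricyclene-fused cyclohexane (cyclomyltaylane skeleton) | CC(=O)OC[C@]12C[C@H](O)[C@H](OC(C)=O)C(C)(C)[C@]13C[C@@H]1[C@H]2[C@]1(C)[C@H]3OC(C)=O | target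

## Step count and risks

Total step count: 14. Longest linear sequence: 13 steps (3 → 17, steps 2 to 14; step 1 is a one-step side branch).

The three steps most likely to fail:

Step 11. The risks are the ring-fusion selectivity (tether endo versus tether exo) and the competing diene isomer that would put the methyl group on a bridgehead. The fallback sets out from 11. Tosylation under amine-only conditions (TsCl, N-methylimidazole, Et3N) gives the (E)-enol tosylate F1. Burgess dehydration gives cyclopentadiene F2 (not isolated). In F2 the sulfonate lies under the diene and only the flat lactone carbonyl faces the ring CH2, so the tether-endo mode is less encumbered; heating at 110 °C gives the endo-tosylate adduct F3. i-Bu2AlH then gives triol F4 and Ac2O/pyridine gives diacetate F5. The endo sulfonate has no anti-periplanar π-assistance, so it is ionised in NaOAc/AcOH at 110 °C; it funnels into the same nortricyclyl cation and the sequence comes back to the route at 17.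

Step 14. The risks are capture of the cation at C9 or C8 (homoallylic acetates) and acyl migration onto O3 in hot acetic acid. The fallback sets out from 15 and separates cage formation from acetate installation. Solvolysis in buffered aqueous acetone (NaHCO3, acetone–H2O, 50 °C) lets water trap the cation and gives the nortricyclane tetraol F6. Acetylation with Ac2O, pyridine and DMAP (cat.) at 0 °C then esterifies O12, O4 and O11 and leaves the axial, doubly 1,3-diaxially shielded 3-OH free, coming back to the route at 17.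

Step 13. The risk is poor discrimination between the C3 and C4 hydroxyls. The fallback sets out from 15. Only the primary hydroxyl is acetylated (AcCl, 2,4,6-collidine, CH2Cl2, −78 °C) to give the 12-O-monoacetate F7. The cis-3,4-diol is then converted into the dibutylstannylene acetal F8 (Bu2SnO, toluene, reflux, not isolated). Opening F8 with AcCl at 0 °C acylates the equatorial O4 regioselectively and comes back to the route at 16.

Further compounds
F1 | step 11 | (1R)-2-(3-hydroxy-3-methylcyclopent-1-en-1-yl)-2-methyl-1-[(2S,4E)-4-{[(4-methylbenzenesulfonyl)oxy]methylidene}-5-oxooxolan-2-yl]propyl 2,2-dimethylpropanoate | Cc1ccc(cc1)S(=O)(=O)O/C=C2/C(=O)O[C@@H](C2)[C@H](OC(=O)C(C)(C)C)C(C)(C)C3=CC(C)(O)CC3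
F2 | step 11 | (1R)-2-methyl-2-(3-methylcyclopenta-1,3-dien-1-yl)-1-[(2S,4E)-4-{[(4-methylbenzenesulfonyl)oxy]methylidene}-5-oxooxolan-2-yl]propyl 2,2-dimethylpropanoate | Cc1ccc(cc1)S(=O)(=O)O/C=C2/C(=O)O[C@@H](C2)[C@H](OC(=O)C(C)(C)C)C(C)(C)C3=CC(C)=CC3
F3 | step 11 | C9 epimer of cycloadduct 14 (9-endo-tosyloxy) | O=C1[C@]23C[C@H](O1)[C@H](OC(=O)C(C)(C)C)C(C)(C)[C@]24C[C@H]([C@H]3OS(=O)(=O)c5ccc(C)cc5)C(C)=C4
F4 | step 11 | C9 epimer of triol tosylate 15 (9-endo-tosyloxy) | OC[C@]12C[C@H](O)[C@H](O)C(C)(C)[C@]13C[C@H]([C@H]2OS(=O)(=O)c4ccc(C)cc4)C(C)=C3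
F5 | step 11 | C9 epimer of diacetate 16 (9-endo-tosyloxy) | CC(=O)OC[C@]12C[C@H](O)[C@H](OC(C)=O)C(C)(C)[C@]13C[C@H]([C@H]2OS(=O)(=O)c4ccc(C)cc4)C(C)=C3
F6 | step 14 | nortricyclane tetraol (17 with all three acetates replaced by OH) | OC[C@]12C[C@H](O)[C@H](O)C(C)(C)[C@]13C[C@@H]1[C@H]2[C@]1(C)[C@H]3O
F7 | step 13 | 12-O-monoacetate of triol tosylate 15 | CC(=O)OC[C@]12C[C@H](O)[C@H](O)C(C)(C)[C@]13C[C@H]([C@@H]2OS(=O)(=O)c4ccc(C)cc4)C(C)=C3
F8 | step 13 | 3,4-O-dibutylstannylene acetal of F7 | CC(=O)OC[C@]12C[C@H](O5)[C@H](O[Sn]5(CCCC)CCCC)C(C)(C)[C@]13C[C@H]([C@@H]2OS(=O)(=O)c4ccc(C)cc4)C(C)=C3
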